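All constants are made up; what happens was integrated by code.

I count turnovers.

Z 2.6 M; E 200 mM (held); time 3.0 h

- G.L and Q together at 3.0 h, in percent of the Z charged
- the change that raises the amount of G.L and Q together at 3.0 h, in percent of the Z charged most ("none" if none brings more than 2 percentage points) (eta / gamma / delta / zeta / none)
- amount of G.L and Q together at 3.0 h, in percent of the Z charged, after eta

- eta: doubling the dissolution coefficient of step 5, all else as stated
- gamma: doubling the solubility in step 5, all else as stated
- delta: doubling the saturation concentration of E, all else as stated
- zeta: doubling the dissolution coefficient of step 1, all else as stated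

- percent here means Z units held: one G2 counts as two
- what is said of G.L includes Q
- a step written with two of one species runs at k times the square of its concentration and takes two of it each time
- Z, Q is a solid; its amount is given per volume of the solution
- at the start none of L is dissolved
- at the start none of Z is in solution
- run time (flask): 3.0 h

    Q ⇌ G.L, rate k1*(cs1 - [G.L]) while solid is left; crystals form when [G.L] > cs1 (cs1 = 0.41 M, k1 = 0.574 min⁻¹)
    E ⇌ L, rate k2*(csat - [L]) (k2 = 8.70 min⁻¹, csat = 200 mM)
    2 G → G2 (k3 = 0.111 L mol⁻¹ min⁻¹)
    G + L → G.L (k4 = 3.82 L mol⁻¹ min⁻¹)
    Z ⇌ G, rate k5*(cs5 - [G]) while solid is left; crystals form when [G] > cs5 (cs5 = 0.054 M, k5 = 1.02 min⁻¹)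
    G.L ⇌ D (K6 = 0.694, k6 = 0.00701 min⁻¹)

- I start with the main step and leave out the rest. Z dissolves and L catches G, a pseudo-first-order capture with L taken at 200 mM.
- G then stands where dissolving equals capture, at 0.0309 M. Taking L at that value is fair, since the transfer coefficient 8.70 min⁻¹ is far above the 0.118 min⁻¹ that G pulls on L. So G.L is made at 0.0236 M min⁻¹, and I reckon that Z lasts 1.84 h, less than the run of 3.0 h. At this stage the answer is 100 percent.
- I add G2. It takes 0.897% of the Z units, so the answer falls to 99.1%.
- I add Q and D. I reckon that dissolved G.L reaches its solubility after about 17.4 min, less than the run, and Q then holds it near there while solid is left.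
- While solid Q is left, D heads for its ceiling, the equilibrium constant times the solubility, which is 10.9% of the charge. With G.L held, D approaches that ceiling at its own return rate, so its lifetime is 99.0 min.
- I get 1.82, counted roughly from the start. That is my quantity, the D turnovers, the run time divided by that lifetime.
- D fills 83.8% of its ceiling, which is 9.17%. My answer is 89.9%.
- Eta, gamma and delta move G, and so the G2 share, but they stay out of the ceiling. Zeta moves neither in my reckoning. Eta lifts the G2 share to 1.14%, which gives 89.7%. Scored by the gain in G2 share against the margin, the choice is none.

- The forecast gives 89.8%, none and 89.5%, and says: "None of the four changes touches that D ceiling much". Its y lies close to mine.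

The flask gives 89.8%, the choice none, and 89.6% after eta. D stands at 9.27% at 3.00 h, beside my 9.17%. The flask with 1.6 M of Z has the same D turnovers, 1.82, since the charge is not in them. Its ceiling is 17.8% of its smaller charge, and 83.8% of that is 14.9%. That flask holds D at 14.8%.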